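Ring A (C3a–C4–C5–C6–C7–C7a, indene numbering) is disconnected to a 4,4-disubstituted 3-ethylcyclohexenone, because the acid carbon C4 is the α-carbon of a β-keto ester and C5–C6–C7 is a latent enone. One catalytic Michael–aldol annulation joins tert-butyl 2-ethyl-3-oxopentanoate to an E-configured 6-silyloxyhex-3-en-2-one, forming C3a–C4 and C5=C6, closing ring A and setting the quaternary C4 and tertiary C3a centres. The enone then receives the C7a arm (trans), the styryl group at C5 and, through its enol triflate, the C7 ethyl group; ring B follows by Dieckmann closure, and both tert-butyl esters fall in the last step.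

Key step: step 3

Assumption: the quinidine-derived primary amine is taken to give the (R)-C4 series drawn; if it gives the antipode, its quinine-derived pseudoenantiomer is used. Locants C1–C7a are those of the target throughout, and numbered carbon building blocks stand on the Reactants line, so the reagent line names only further donors of atoms.

Step 1
Reactants: 1 tert-butyl 3-oxopentanoate; 2 iodoethane
Product: 3 tert-butyl 2-ethyl-3-oxopentanoate (racemic, α-centre labile)
Conditions: K2CO3, acetone, reflux
Reagents that add atoms: none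
Why: C-alkylation of a β-keto ester enolate with a primary iodide (acetoacetic ester alkylation) is reliable and leaves the one α-hydrogen needed for step 3, and no fixed stereocentre is created.

Step 2
Reactants: 4 3-(tert-butyldimethylsilyloxy)propan-1-ol; 5 1-(triphenylphosphoranylidene)propan-2-one
Product: 7 (E)-6-(tert-butyldimethylsilyloxy)hex-3-en-2-one, via 3-(tert-butyldimethylsilyloxy)propanal 6 (not isolated)
Conditions: IBX (1.5 equiv), 5 (1.3 equiv), DMSO, rt to 40 °C
Reagents that add atoms: none
Why: In this tandem IBX oxidation–Wittig olefination the stabilised acyl ylide traps the sensitive β-silyloxy aldehyde as it forms and, as stabilised ylides do, gives the E-enone.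

Step 3
Reactants: 3 tert-butyl 2-ethyl-3-oxopentanoate; 7 (E)-6-(tert-butyldimethylsilyloxy)hex-3-en-2-one
Product: 9 tert-butyl (1R,6S)-6-[2-(tert-butyldimethylsilyloxy)ethyl]-1,2-diethyl-4-oxocyclohex-2-ene-1-carboxylate, via open-chain Michael adduct 8 (not isolated)
Conditions: 9-amino-9-deoxy-epi-quinidine (20 mol %), 2-fluorobenzoic acid (40 mol %), toluene, 40 °C; then pyrrolidine/AcOH (30 mol % each), 60 °C
Reagents that add atoms: none
Why: The primary amine converts 7 into an E-iminium ion, the chelated Z-enol of 3, held by the protonated quinuclidine, attacks its β-carbon (C3a) through C4, and the acetyl group, left as the terminal enamine, then adds to the propanoyl carbonyl next to C4 and loses water, so that C3a–C4 and C5=C6 form and ring A closes. The closest known reaction type is the amine-catalysed asymmetric Michael addition of α-substituted β-keto esters to β-substituted enones carried on into an aldol condensation (Robinson annulation). Ring A closes in the 6-(enolendo)-exo-trig mode. The quaternary centre C4 is controlled by the catalyst, which shields one face of the enol, and C3a by the face of the E-iminium ion exposed in the same ion pair, so both are fixed in one C–C bond formation and neither can epimerise later (C4 has no hydrogen, C3a is β to the ketone). The step needs the adduct in which the C4 ethyl group and the C3a chain become cis on the ring, which the defined E alkene of 7 and the single enol geometry of 3 reduce to one face pairing, and it needs closure from the acetyl methyl, which is secured because the propanoyl ketone beside the quaternary C4 is too hindered to form an enamine and attack from the internal enamine carbon would give a four-membered ring.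

Step 4
Reactants: 9 key cyclohexenone; 10 tert-butyl bromoacetate
Product: 11 tert-butyl (1R,5S,6S)-5-(2-tert-butoxy-2-oxoethyl)-6-[2-(tert-butyldimethylsilyloxy)ethyl]-1,2-diethyl-4-oxocyclohex-2-ene-1-carboxylate
Conditions: LDA, THF, −78 °C; then 10, DMPU, −78 to −30 °C
Reagents that add atoms: none
Why: LDA removes a C7a (α′) proton under kinetic control to give the cross-conjugated dienolate, and its SN2 alkylation (ketone enolate alkylation) takes place anti to the C3a chain and the pseudo-axial C4 ethyl group, so the new arm is trans to the C3a chain, which is also the preferred diequatorial arrangement at this still epimerisable centre.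

Step 5
Reactants: 11 C7a-alkylated enone
Product: 12 2-[(1S,2R,6S)-2-(tert-butoxycarbonyl)-6-(2-tert-butoxy-2-oxoethyl)-2,3-diethyl-5-oxocyclohex-3-en-1-yl]acetic acid
Conditions: Jones reagent (CrO3, H2SO4, H2O), acetone, 0 °C
Reagents that add atoms: water, O
Why: In this Jones oxidation the acidic medium cleaves the primary silyl ether and chromic acid takes the freed alcohol through the aldehyde hydrate to the acid in one operation, while the tert-butyl esters and the enone are expected to survive at 0 °C, and no stereocentre is formed.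

Step 6
Reactants: 12 acid
Product: 13 tert-butyl (1R,5S,6S)-5-(2-tert-butoxy-2-oxoethyl)-1,2-diethyl-6-(2-methoxy-2-oxoethyl)-4-oxocyclohex-2-ene-1-carboxylate
Conditions: MeI, K2CO3, DMF, rt
Reagents that add atoms: iodomethane, CI
Why: SN2 O-alkylation of the carboxylate gives the methyl ester that will act as the acyl acceptor in step 10, the weak base leaving the tert-butyl esters and the thermodynamically settled C7a centre untouched, and no stereocentre is formed.

Step 7
Reactants: 13 methyl ester enone; 14 (E)-(2-bromoethenyl)benzene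
Product: 15 C6=C7 trimethylsilyl enol ether of the C5 styryl adduct (styryl cis to the C4 ester, trans to the C4 ethyl)
Conditions: 14, Mg, THF; the Grignard solution added slowly to 13, CuBr·SMe2 (20 mol %), TMSCl, DMPU, THF, −78 to −40 °C; Et3N, aq NaHCO3 work-up
Reagents that add atoms: chlorotrimethylsilane, C[Si](C)(C)Cl
Why: This is a copper-catalysed, TMSCl-accelerated conjugate addition of an alkenyl Grignard reagent, in which the styryl group enters C5 axially on the half-chair from the face opposite the pseudo-axial C4 ethyl group and the enolate is trapped regiospecifically on oxygen.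

Step 8
Reactants: 15 silyl enol ether
Product: 16 the corresponding C6=C7 enol triflate
Conditions: CsF, PhNTf2, DME, rt
Reagents that add atoms: N-phenylbis(trifluoromethanesulfonimide), O=S(=O)(N(c1ccccc1)S(=O)(=O)C(F)(F)F)C(F)(F)F
Why: Fluoride cleaves the Si–O bond and the caesium enolate is triflated on oxygen by PhNTf2 before it can equilibrate (enol triflate formation from a silyl enol ether), which keeps the double bond at C6=C7, and no stereocentre is formed.

Step 9
Reactants: 16 enol triflate; 17 diethylzinc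
Product: 18 tert-butyl 5-(2-tert-butoxy-2-oxoethyl)-1,2,4-triethyl-6-(2-methoxy-2-oxoethyl)-2-[(E)-2-phenylethenyl]cyclohex-3-ene-1-carboxylate
Conditions: Pd(dppf)Cl2 (5 mol %), THF, 50 °C
Reagents that add atoms: none
Why: In this Negishi coupling of an alkenyl triflate the wide-bite-angle dppf ligand favours reductive elimination over β-hydride elimination, the three esters are inert to the organozinc reagent, and no stereocentre is touched.

Step 10
Reactants: 18 triester; 2 iodoethane
Product: 20 di-tert-butyl 1,4,5,7-tetraethyl-2-oxo-5-[(E)-2-phenylethenyl]-2,3,3a,4,5,7a-hexahydro-1H-indene-1,4-dicarboxylate (trans-fused), via Dieckmann β-keto ester 19 (not isolated)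
Conditions: KOtBu, THF, 0 °C to rt; then 2, DMF co-solvent, 40 °C
Reagents that add atoms: none
Why: In the Dieckmann condensation the enolate of the C7a acetate arm attacks the methyl ester of the trans C3a arm (the tert-butyl esters are poor acceptors, so only this direction is open) to give the trans-fused cyclopentanone as its stabilised enolate, which is C-ethylated in the same flask (β-keto ester alkylation), and the C1 centre so formed is temporary and is reset in step 12.

Step 11
Reactants: 20 C1-ethyl β-keto ester; 2 iodoethane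
Product: 21 di-tert-butyl 1,3,4,5,7-pentaethyl-2-oxo-5-[(E)-2-phenylethenyl]-2,3,3a,4,5,7a-hexahydro-1H-indene-1,4-dicarboxylate (C3 ethyl cis to H3a)
Conditions: LDA, THF, −78 °C; then 2, DMPU, −78 to 0 °C
Reagents that add atoms: none
Why: C3 is the only enolisable position, and alkylation of its lithium enolate (ketone enolate alkylation) occurs on the face away from the pseudo-axial C4 ethyl group, which places the C3 ethyl group cis to H3a, also the more stable arrangement.

Step 12
Reactants: 21 pentaethyl diester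
Product: 23 (1S,3S,3aR,4R,5S,7aR)-1,3,4,5,7-pentaethyl-2-oxo-5-[(E)-2-phenylethenyl]-2,3,3a,4,5,7a-hexahydro-1H-indene-4-carboxylic acid, via β-keto diacid 22 (not isolated)
Conditions: TFA/CH2Cl2 (1:4), 0 °C to rt; evaporate; toluene, 80 °C
Reagents that add atoms: none
Why: Acidolysis removes both tert-butyl groups as isobutene without attack at the congested carbonyl groups and the β-keto acid then decarboxylates thermally, the C1 enol being protonated anti to the pseudo-axial C7a–H bond (torsional control), which should leave the C1 ethyl group pseudo-equatorial and cis to H7a.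

Compound list

1 | tert-butyl 3-oxopentanoate | CCC(=O)CC(=O)OC(C)(C)C | starting material
2 | iodoethane | CCI | starting material
3 | tert-butyl 2-ethyl-3-oxopentanoate (racemic) | CCC(=O)C(CC)C(=O)OC(C)(C)C | intermediate
4 | 3-(tert-butyldimethylsilyloxy)propan-1-ol | OCCCO[Si](C)(C)C(C)(C)C | starting material
5 | 1-(triphenylphosphoranylidene)propan-2-one | CC(=O)C=P(c1ccccc1)(c1ccccc1)c1ccccc1 | starting material
6 | 3-(tert-butyldimethylsilyloxy)propanal | O=CCCO[Si](C)(C)C(C)(C)C | intermediate (not isolated)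
7 | (E)-6-(tert-butyldimethylsilyloxy)hex-3-en-2-one | CC(=O)/C=C/CCO[Si](C)(C)C(C)(C)C | intermediate
8 | tert-butyl (2R,3S)-3-[2-(tert-butyldimethylsilyloxy)ethyl]-2-ethyl-5-oxo-2-propanoylhexanoate | CCC(=O)[C@](CC)(C(=O)OC(C)(C)C)[C@@H](CCO[Si](C)(C)C(C)(C)C)CC(C)=O | intermediate (not isolated)
9 | tert-butyl (1R,6S)-6-[2-(tert-butyldimethylsilyloxy)ethyl]-1,2-diethyl-4-oxocyclohex-2-ene-1-carboxylate (C4 ethyl cis to the C3a chain) | O=C1C=C(CC)[C@](CC)(C(=O)OC(C)(C)C)[C@@H](CCO[Si](C)(C)C(C)(C)C)C1 | intermediate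
10 | tert-butyl bromoacetate | BrCC(=O)OC(C)(C)C | starting material
11 | tert-butyl (1R,5S,6S)-5-(2-tert-butoxy-2-oxoethyl)-6-[2-(tert-butyldimethylsilyloxy)ethyl]-1,2-diethyl-4-oxocyclohex-2-ene-1-carboxylate (C7a arm trans to the C3a chain) | O=C1C=C(CC)[C@](CC)(C(=O)OC(C)(C)C)[C@@H](CCO[Si](C)(C)C(C)(C)C)[C@@H]1CC(=O)OC(C)(C)C | intermediate
12 | 2-[(1S,2R,6S)-2-(tert-butoxycarbonyl)-6-(2-tert-butoxy-2-oxoethyl)-2,3-diethyl-5-oxocyclohex-3-en-1-yl]acetic acid | O=C1C=C(CC)[C@](CC)(C(=O)OC(C)(C)C)[C@@H](CC(=O)O)[C@@H]1CC(=O)OC(C)(C)C | intermediate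
13 | tert-butyl (1R,5S,6S)-5-(2-tert-butoxy-2-oxoethyl)-1,2-diethyl-6-(2-methoxy-2-oxoethyl)-4-oxocyclohex-2-ene-1-carboxylate | O=C1C=C(CC)[C@](CC)(C(=O)OC(C)(C)C)[C@@H](CC(=O)OC)[C@@H]1CC(=O)OC(C)(C)C | intermediate
14 | (E)-(2-bromoethenyl)benzene | Br/C=C/c1ccccc1 | starting material
15 | tert-butyl 5-(2-tert-butoxy-2-oxoethyl)-1,2-diethyl-6-(2-methoxy-2-oxoethyl)-2-[(E)-2-phenylethenyl]-4-(trimethylsilyloxy)cyclohex-3-ene-1-carboxylate (styryl cis to the C4 ester; other centres as in 13) | C[Si](C)(C)OC1=C[C@@](/C=C/c2ccccc2)(CC)[C@](CC)(C(=O)OC(C)(C)C)[C@@H](CC(=O)OC)[C@@H]1CC(=O)OC(C)(C)C | intermediate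
16 | tert-butyl 5-(2-tert-butoxy-2-oxoethyl)-1,2-diethyl-6-(2-methoxy-2-oxoethyl)-2-[(E)-2-phenylethenyl]-4-(trifluoromethylsulfonyloxy)cyclohex-3-ene-1-carboxylate (configuration as in 15) | O=S(=O)(OC1=C[C@@](/C=C/c2ccccc2)(CC)[C@](CC)(C(=O)OC(C)(C)C)[C@@H](CC(=O)OC)[C@@H]1CC(=O)OC(C)(C)C)C(F)(F)F | intermediate
17 | diethylzinc | CC[Zn]CC | starting material
18 | tert-butyl 5-(2-tert-butoxy-2-oxoethyl)-1,2,4-triethyl-6-(2-methoxy-2-oxoethyl)-2-[(E)-2-phenylethenyl]cyclohex-3-ene-1-carboxylate (configuration as in 15) | CCC1=C[C@@](/C=C/c2ccccc2)(CC)[C@](CC)(C(=O)OC(C)(C)C)[C@@H](CC(=O)OC)[C@@H]1CC(=O)OC(C)(C)C | intermediate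
19 | di-tert-butyl 4,5,7-triethyl-2-oxo-5-[(E)-2-phenylethenyl]-2,3,3a,4,5,7a-hexahydro-1H-indene-1,4-dicarboxylate (trans-fused; C1 enolisable, potassium enolate in the flask) | CCC1=C[C@@](/C=C/c2ccccc2)(CC)[C@](CC)(C(=O)OC(C)(C)C)[C@@H]2[C@@H]1C(C(=O)OC(C)(C)C)C(=O)C2 | intermediate (not isolated)
20 | di-tert-butyl 1,4,5,7-tetraethyl-2-oxo-5-[(E)-2-phenylethenyl]-2,3,3a,4,5,7a-hexahydro-1H-indene-1,4-dicarboxylate (trans-fused; C1 drawn with ethyl anti to H7a, of no consequence) | CCC1=C[C@@](/C=C/c2ccccc2)(CC)[C@](CC)(C(=O)OC(C)(C)C)[C@@H]2[C@@H]1[C@](CC)(C(=O)OC(C)(C)C)C(=O)C2 | intermediate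
21 | di-tert-butyl 1,3,4,5,7-pentaethyl-2-oxo-5-[(E)-2-phenylethenyl]-2,3,3a,4,5,7a-hexahydro-1H-indene-1,4-dicarboxylate (C3 ethyl cis to H3a) | CCC1=C[C@@](/C=C/c2ccccc2)(CC)[C@](CC)(C(=O)OC(C)(C)C)[C@@H]2[C@@H]1[C@](CC)(C(=O)OC(C)(C)C)C(=O)[C@H]2CC | intermediate
22 | 1,3,4,5,7-pentaethyl-2-oxo-5-[(E)-2-phenylethenyl]-2,3,3a,4,5,7a-hexahydro-1H-indene-1,4-dicarboxylic acid (configuration as in 21) | CCC1=C[C@@](/C=C/c2ccccc2)(CC)[C@](CC)(C(=O)O)[C@@H]2[C@@H]1[C@](CC)(C(=O)O)C(=O)[C@H]2CC | intermediate (not isolated)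
23 | (1S,3S,3aR,4R,5S,7aR)-1,3,4,5,7-pentaethyl-2-oxo-5-[(E)-2-phenylethenyl]-2,3,3a,4,5,7a-hexahydro-1H-indene-4-carboxylic acid | CCC1=C[C@@](/C=C/c2ccccc2)(CC)[C@](CC)(C(=O)O)[C@@H]2[C@@H]1[C@H](CC)C(=O)[C@H]2CC | target

Total step count: 12. Longest linear sequence: 11 steps (4 to 23 through steps 2–12; equally 1 to 23 through steps 1 and 3–12).

Steps most likely to fail

1. Step 3. The fully substituted donor may add slowly and reversibly, so the adduct can revert on warming, the two faces may be poorly differentiated, and ring closure may stall at the ketol or start from the propanoyl methylene. The fallback sets out from 4 and 3 and comes back at 9. Alcohol 4 is oxidised under Swern conditions and aldehyde 6 is isolated. A single Horner–Wadsworth–Emmons reaction with tetramethyl (2-oxopropane-1,3-diyl)bis(phosphonate) and one equivalent of K2CO3 gives dimethyl [(E)-6-(tert-butyldimethylsilyloxy)-2-oxohex-3-en-1-yl]phosphonate F1. Keto ester 3 is added to F1 under a bifunctional cinchona squaramide (Brønsted-base and hydrogen-bond catalysis at or below room temperature, no iminium ion) to give tert-butyl (2R,3S)-3-[2-(tert-butyldimethylsilyloxy)ethyl]-6-(dimethoxyphosphoryl)-2-ethyl-5-oxo-2-propanoylhexanoate F2. An intramolecular HWE olefination (LiCl, i-Pr2NEt, MeCN) then closes ring A irreversibly and only at the propanoyl ketone, giving 9.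

2. Step 7. The organocopper reagent may deprotonate C7a or fail to reach C5, a β-carbon flanked by the quaternary C4, and the alkenyl reagent may lose part of its E geometry. The fallback sets out from 13 and comes back at 18. The smaller vinyl nucleophile (vinylmagnesium bromide, CuBr·SMe2, TMSCl, DMPU, as in step 7) gives tert-butyl 5-(2-tert-butoxy-2-oxoethyl)-2-ethenyl-1,2-diethyl-6-(2-methoxy-2-oxoethyl)-4-(trimethylsilyloxy)cyclohex-3-ene-1-carboxylate F3. CsF and PhNTf2 convert it into the enol triflate F4, and Negishi coupling with 17 gives tert-butyl 5-(2-tert-butoxy-2-oxoethyl)-2-ethenyl-1,2,4-triethyl-6-(2-methoxy-2-oxoethyl)cyclohex-3-ene-1-carboxylate F5. A Heck arylation with iodobenzene (Pd(OAc)2, Bu4NCl, NaHCO3, DMF, 80 °C) on the only monosubstituted alkene then builds the styryl unit, its E geometry fixed by syn β-hydride elimination, and gives 18.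

3. Step 12. Ketonisation of the C1 enol may show poor facial selectivity and deliver the C1 epimer. The fallback sets out from 18 and comes back at 23. The Dieckmann closure is run without alkyl halide and β-keto ester 19 is isolated. Its dianion (LDA, 2.2 equiv) is ethylated at the γ-carbon C3 with one equivalent of 2 to give di-tert-butyl 3,4,5,7-tetraethyl-2-oxo-5-[(E)-2-phenylethenyl]-2,3,3a,4,5,7a-hexahydro-1H-indene-1,4-dicarboxylate F6. TFA and then heat remove both tert-butyl groups and the C1 carboxyl to give 3,4,5,7-tetraethyl-2-oxo-5-[(E)-2-phenylethenyl]-2,3,3a,4,5,7a-hexahydro-1H-indene-4-carboxylic acid F7. Kinetic deprotonation of its carboxylate at the C1 methylene (LDA, 2.2 equiv, −78 °C) and alkylation with 2 introduce the C1 ethyl group last. The carbon substituent, not the proton, then enters on the face preferred at C1, and acidification gives 23.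

Further compounds

F1 | step 3 | dimethyl [(E)-6-(tert-butyldimethylsilyloxy)-2-oxohex-3-en-1-yl]phosphonate | COP(=O)(OC)CC(=O)/C=C/CCO[Si](C)(C)C(C)(C)C
F2 | step 3 | tert-butyl (2R,3S)-3-[2-(tert-butyldimethylsilyloxy)ethyl]-6-(dimethoxyphosphoryl)-2-ethyl-5-oxo-2-propanoylhexanoate | CCC(=O)[C@](CC)(C(=O)OC(C)(C)C)[C@@H](CCO[Si](C)(C)C(C)(C)C)CC(=O)CP(=O)(OC)OC
F3 | step 7 | tert-butyl 5-(2-tert-butoxy-2-oxoethyl)-2-ethenyl-1,2-diethyl-6-(2-methoxy-2-oxoethyl)-4-(trimethylsilyloxy)cyclohex-3-ene-1-carboxylate | C[Si](C)(C)OC1=C[C@@](C=C)(CC)[C@](CC)(C(=O)OC(C)(C)C)[C@@H](CC(=O)OC)[C@@H]1CC(=O)OC(C)(C)C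
F4 | step 7 | tert-butyl 5-(2-tert-butoxy-2-oxoethyl)-2-ethenyl-1,2-diethyl-6-(2-methoxy-2-oxoethyl)-4-(trifluoromethylsulfonyloxy)cyclohex-3-ene-1-carboxylate | O=S(=O)(OC1=C[C@@](C=C)(CC)[C@](CC)(C(=O)OC(C)(C)C)[C@@H](CC(=O)OC)[C@@H]1CC(=O)OC(C)(C)C)C(F)(F)F
F5 | step 7 | tert-butyl 5-(2-tert-butoxy-2-oxoethyl)-2-ethenyl-1,2,4-triethyl-6-(2-methoxy-2-oxoethyl)cyclohex-3-ene-1-carboxylate | CCC1=C[C@@](C=C)(CC)[C@](CC)(C(=O)OC(C)(C)C)[C@@H](CC(=O)OC)[C@@H]1CC(=O)OC(C)(C)C
F6 | step 12 | di-tert-butyl 3,4,5,7-tetraethyl-2-oxo-5-[(E)-2-phenylethenyl]-2,3,3a,4,5,7a-hexahydro-1H-indene-1,4-dicarboxylate | CCC1=C[C@@](/C=C/c2ccccc2)(CC)[C@](CC)(C(=O)OC(C)(C)C)[C@@H]2[C@@H]1C(C(=O)OC(C)(C)C)C(=O)[C@H]2CC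
F7 | step 12 | 3,4,5,7-tetraethyl-2-oxo-5-[(E)-2-phenylethenyl]-2,3,3a,4,5,7a-hexahydro-1H-indene-4-carboxylic acid | CCC1=C[C@@](/C=C/c2ccccc2)(CC)[C@](CC)(C(=O)O)[C@@H]2[C@@H]1CC(=O)[C@H]2CC
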